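**Retrosynthetic overview**

1. Target ⇐ acid removal of three MOM ethers ⇐ (2S)-flavanone, made by ligand-controlled rhodium-catalysed 1,4-addition of a 2,4-bis(MOM-oxy)phenylboronic acid to a 6-substituted chromone (C2–aryl bond).
2. All-trans aroylcyclohexene ⇐ hydrolysis and decarboxylation of a cis-fused β-keto aryl lactone, which reveals an epimerisable C–H that settles trans to both neighbours.
3. Lactone ⇐ one operation: Knoevenagel/lactonisation of 2,4-dihydroxybenzaldehyde with an aroylacetate to a 3-aroylcoumarin (a cis-locked stand-in for the chalcone), then endo Diels–Alder addition to a 6-dienylchromone.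
4. Dienylchromone ⇐ 6-iodochromone + vinylboronate + sulcatone enol triflate (Heck, then Suzuki); chromone ⇐ phloroacetophenone + orthoformate.
5. Ring order: pyranone ring C (step 1) → coumarin lactone and cyclohexene together (step 8) → lactone opened again (step 9); all benzene rings are bought.

Assumption: compounds 19, 20 and 21 are racemates, named and drawn as the enantiomer that is carried on to 28; the cyclohexene carbons are called C1' (chromone-bearing), C5' (dihydroxyphenyl-bearing) and C6' (aroyl-bearing).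

The target was read as the (2S)-flavanone carrying the (1'R,5'S,6'R) all-trans cyclohexene. The key cycloaddition gives a racemate: the absolute configuration of the three cyclohexene centres is obtained by separating two diastereomers after step 12 (at most half the material), not by asymmetric induction.

**Route**

Step 1
Reactants: 1 1-(2,4,6-trihydroxyphenyl)ethanone
Product: 3 5,7-dihydroxy-4H-chromen-4-one, via ethoxychromenylium perchlorate 2 (not isolated)
Conditions: HC(OEt)3 (5 equiv), 70% HClO4 (1.2 equiv), rt, 16 h; then H2O, 90 °C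
Reagents that add atoms: triethyl orthoformate, CCOC(OCC)OCC; water, O
Why: Acid-promoted condensation of a 2-hydroxyacetophenone with triethyl orthoformate (C-formylation of the methyl ketone, closure through an ortho hydroxyl, hydrolysis of the 4-ethoxypyrylium salt) is a classical chromone synthesis, and the symmetry of 1 means either ortho hydroxyl gives the same ring C; no stereocentre is formed.

Step 2
Reactants: 3 5,7-dihydroxy-4H-chromen-4-one
Product: 4 5-hydroxy-7-(methoxymethoxy)-4H-chromen-4-one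
Conditions: MOMCl (1.05 equiv), iPr2NEt, CH2Cl2, 0 °C
Reagents that add atoms: chloromethyl methyl ether, COCCl
Why: O-Alkylation (Williamson type) takes place at the acidic free 7-OH because the 5-OH is tied up in a hydrogen bond to the C4 carbonyl; no stereocentre is formed.

Step 3
Reactants: 4 5-hydroxy-7-(methoxymethoxy)-4H-chromen-4-one
Product: 5 5-hydroxy-6-iodo-7-(methoxymethoxy)-4H-chromen-4-one
Conditions: NIS (1.05 equiv), DMF, rt, dark
Reagents that add atoms: N-iodosuccinimide, O=C1CCC(=O)N1I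
Why: Electrophilic aromatic iodination of 5-hydroxy-7-alkoxy chromones under neutral conditions is directed by the free chelated 5-OH to its ortho position C6 and not to C8; no stereocentre is formed.

Step 4
Reactants: 6 6-methylhept-5-en-2-one
Product: 8 6-methylhepta-1,5-dien-2-yl trifluoromethanesulfonate, via lithium enolate 7 (not isolated)
Conditions: LiN(iPr)2, THF, −78 °C; then PhNTf2, −78 to 0 °C
Reagents that add atoms: N-phenylbis(trifluoromethanesulfonimide), O=S(=O)(N(c1ccccc1)S(=O)(=O)C(F)(F)F)C(F)(F)F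
Why: Kinetic deprotonation of the methyl ketone at the methyl group and O-sulfonylation of the terminal enolate (enol triflate formation) give the 1,1-disubstituted alkenyl triflate; no stereocentre is formed.

Step 5
Reactants: 8 6-methylhepta-1,5-dien-2-yl trifluoromethanesulfonate; 9 2-ethenyl-4,4,5,5-tetramethyl-1,3,2-dioxaborolane; 5 5-hydroxy-6-iodo-7-(methoxymethoxy)-4H-chromen-4-one
Product: 11 5-hydroxy-7-(methoxymethoxy)-6-[(1E)-7-methyl-3-methylideneocta-1,6-dien-1-yl]-4H-chromen-4-one, via dienylboronate 10 (not isolated)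
Conditions: 8 (1.3 equiv), 9 (1.1 equiv), Pd(OAc)2 (5 mol %), P(o-tol)3, Et3N, MeCN, 70 °C; then 5 (1.0 equiv), SPhos, K2CO3, H2O, 60 °C
Reagents that add atoms: none
Why: A Heck–Mizoroki reaction of the alkenyl triflate with the vinylboronate under amine base keeps the C–B bond and gives the (E)-dienylboronate by syn insertion and syn β-hydride elimination, and adding aqueous carbonate and iodide 5 switches the same palladium catalyst to a Suzuki–Miyaura coupling that transfers the dienyl group with retention of the E geometry.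

Step 6
Reactants: 12 1-(4-hydroxyphenyl)ethanone; 13 1-bromo-3-methylbut-2-ene
Product: 15 1-[4-hydroxy-3-(3-methylbut-2-en-1-yl)phenyl]ethanone, via sodium phenolate 14 (not isolated)
Conditions: NaH (1.05 equiv), toluene, 0 °C; then 13 (1.1 equiv), rt to 50 °C
Reagents that add atoms: none
Why: C-Alkylation of a sodium phenoxide in a non-polar solvent (ortho-prenylation through the unsubstituted allyl terminus) places the prenyl group ortho to oxygen, the O-prenyl ether being removed by chromatography; no stereocentre is formed.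

Step 7
Reactants: 15 1-[4-hydroxy-3-(3-methylbut-2-en-1-yl)phenyl]ethanone
Product: 16 ethyl 3-[4-hydroxy-3-(3-methylbut-2-en-1-yl)phenyl]-3-oxopropanoate
Conditions: NaH (3.5 equiv), (EtO)2CO (4 equiv), THF, reflux; then AcOH, 0 °C
Reagents that add atoms: diethyl carbonate, CCOC(=O)OCC
Why: Crossed Claisen condensation of the ketone enolate (formed beside the phenoxide by excess NaH) with diethyl carbonate is driven by deprotonation of the β-keto ester product; no stereocentre is formed.

Step 8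
Reactants: 17 2,4-dihydroxybenzaldehyde; 16 ethyl 3-[4-hydroxy-3-(3-methylbut-2-en-1-yl)phenyl]-3-oxopropanoate; 11 5-hydroxy-7-(methoxymethoxy)-6-[(1E)-7-methyl-3-methylideneocta-1,6-dien-1-yl]-4H-chromen-4-one
Product: 19 rac-(6aS,7S,10aR)-3-hydroxy-6a-[4-hydroxy-3-(3-methylbut-2-en-1-yl)benzoyl]-7-[5-hydroxy-7-(methoxymethoxy)-4-oxo-4H-chromen-6-yl]-9-(4-methylpent-3-en-1-yl)-6a,7,10,10a-tetrahydro-6H-benzo[c]chromen-6-one, via 3-aroylcoumarin 18 (not isolated)
Conditions: 17 and 16 (1.5 equiv each), piperidine (10 mol %), AcOH (10 mol %), EtOH, 60 °C, 2 h; evaporate in the same flask; then 11 (1.0 equiv), BHT, 1,2-dichlorobenzene, 135 °C, sealed tube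
Reagents that add atoms: none
Why: Proposed new method: Knoevenagel condensation with lactonisation builds the 3-aroylcoumarin 18 (first ring), a cis-locked, doubly activated surrogate of the (E)-chalcone, and its C3=C4 bond then adds to diene 11 in a normal-demand Diels–Alder reaction (second ring) in which the nucleophilic CH2 terminus of the 1-aryl-3-alkyl diene bonds to the coumarin β-carbon and the flat benzopyranone lies endo under the diene while the out-of-plane aroyl group points away, so that the chromone-bearing carbon, the lactone carbonyl and the fused aryl ring end up on one face (C1'/C5' cis) and the aroyl group on the other, as a racemate; the closest known chemistry is the piperidine-catalysed synthesis of 3-acylcoumarins from salicylaldehydes, thermal and high-pressure Diels–Alder additions of 3-acyl- and 3-nitrocoumarins to 1,3-dienes, and domino Knoevenagel/cycloaddition sequences.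

Step 9
Reactants: 19 rac-(6aS,7S,10aR)-lactone cycloadduct
Product: 21 rac-6-[(1R,5S,6R)-5-(2,4-dihydroxyphenyl)-6-[4-hydroxy-3-(3-methylbut-2-en-1-yl)benzoyl]-3-(4-methylpent-3-en-1-yl)cyclohex-2-en-1-yl]-5-hydroxy-7-(methoxymethoxy)-4H-chromen-4-one, via β-keto acid 20 (not isolated)
Conditions: LiOH (6 equiv), THF/H2O 3:1, 0 °C, 1 h; AcOH to pH 4, 45 °C; then DBU, THF, rt
Reagents that add atoms: none
Why: Saponification of the activated aryl lactone, decarboxylation of the α,α-disubstituted β-keto acid and base-mediated epimerisation of the newly enolisable C6' (α to the aryl ketone) give the thermodynamic all-equatorial isomer with the aroyl group trans to both neighbours, while the cis relationship of C1' and C5' fixed in step 8 is untouched.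

Step 10
Reactants: 22 4-bromobenzene-1,3-diol
Product: 23 1-bromo-2,4-bis(methoxymethoxy)benzene
Conditions: MOMCl (2.4 equiv), iPr2NEt, CH2Cl2, 0 °C to rt
Reagents that add atoms: chloromethyl methyl ether, COCCl
Why: Double O-alkylation of both phenols gives the base-stable, acid-labile bis-acetal needed for the lithiation that follows; no stereocentre is formed.

Step 11
Reactants: 23 1-bromo-2,4-bis(methoxymethoxy)benzene
Product: 26 [2,4-bis(methoxymethoxy)phenyl]boronic acid, via aryllithium 24 (not isolated), via lithium borate 25 (not isolated)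
Conditions: n-BuLi (1.05 equiv), THF, −78 °C; B(OiPr)3 (1.3 equiv), −78 °C to rt; 1 M HCl to pH 6, 0 °C
Reagents that add atoms: triisopropyl borate, CC(C)OB(OC(C)C)OC(C)C; water, O
Why: Bromine–lithium exchange, borylation with a trialkyl borate and mild hydrolysis is the standard route to arylboronic acids, and the MOM ethers survive both the aryllithium and the pH 6 work-up; no stereocentre is formed.

Step 12
Reactants: 21 rac all-trans cyclohexenyl chromone; 26 [2,4-bis(methoxymethoxy)phenyl]boronic acid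
Product: 27 (2S)-2-[2,4-bis(methoxymethoxy)phenyl]-6-[(1R,5S,6R)-5-(2,4-dihydroxyphenyl)-6-[4-hydroxy-3-(3-methylbut-2-en-1-yl)benzoyl]-3-(4-methylpent-3-en-1-yl)cyclohex-2-en-1-yl]-5-hydroxy-7-(methoxymethoxy)-2,3-dihydro-4H-chromen-4-one
Conditions: [RhCl(C2H4)2]2 (3 mol %), (S)-MeO-F12-BIPHEP (7 mol %), KOH (0.3 equiv), 26 (4 equiv), toluene/H2O 10:1, 40 °C; the two diastereomers are separated by chromatography
Reagents that add atoms: none
Why: Rhodium-catalysed asymmetric 1,4-addition of an arylboronic acid to a chromone (Hayashi–Miyaura reaction) creates C2 as S under control of the (S)-biaryl bisphosphine (same enone face as in the (S)-BINAP addition to cyclohexenone, independent of the remote cyclohexene), so racemic 21 gives two separable diastereomers and isolating the (2S,1'R,5'S,6'R) isomer fixes the absolute configuration of the three cyclohexene centres.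

Step 13
Reactants: 27 tris-MOM flavanone
Product: 28 (2S)-2-(2,4-dihydroxyphenyl)-6-[(1R,5S,6R)-5-(2,4-dihydroxyphenyl)-6-[4-hydroxy-3-(3-methylbut-2-en-1-yl)benzoyl]-3-(4-methylpent-3-en-1-yl)cyclohex-2-en-1-yl]-5,7-dihydroxy-2,3-dihydro-4H-chromen-4-one
Conditions: 3 M HCl, MeOH, 25–40 °C
Reagents that add atoms: none
Why: Acid-catalysed acetal exchange in methanol cleaves the three MOM ethers as dimethoxymethane under conditions mild enough to leave the prenyl and 4-methylpent-3-enyl alkenes, the flavanone C2 centre and the already thermodynamic C6' centre unchanged.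

**Compound list**

1 | 1-(2,4,6-trihydroxyphenyl)ethanone | CC(=O)c1c(O)cc(O)cc1O | starting material
2 | 4-ethoxy-5,7-dihydroxychromenylium perchlorate | CCOc1cc[o+]c2cc(O)cc(O)c12.[O-]Cl(=O)(=O)=O | intermediate
3 | 5,7-dihydroxy-4H-chromen-4-one | O=c1ccoc2cc(O)cc(O)c12 | intermediate
4 | 5-hydroxy-7-(methoxymethoxy)-4H-chromen-4-one | O=c1ccoc2cc(OCOC)cc(O)c12 | intermediate
5 | 5-hydroxy-6-iodo-7-(methoxymethoxy)-4H-chromen-4-one | O=c1ccoc2cc(OCOC)c(I)c(O)c12 | intermediate
6 | 6-methylhept-5-en-2-one | CC(=O)CCC=C(C)C | starting material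
7 | lithium 6-methylhepta-1,5-dien-2-olate | C=C([O-])CCC=C(C)C.[Li+] | intermediate
8 | 6-methylhepta-1,5-dien-2-yl trifluoromethanesulfonate | C=C(CCC=C(C)C)OS(=O)(=O)C(F)(F)F | intermediate
9 | 2-ethenyl-4,4,5,5-tetramethyl-1,3,2-dioxaborolane | C=CB1OC(C)(C)C(C)(C)O1 | starting material
10 | 4,4,5,5-tetramethyl-2-[(1E)-7-methyl-3-methylideneocta-1,6-dien-1-yl]-1,3,2-dioxaborolane | CC(C)=CCCC(=C)/C=C/B1OC(C)(C)C(C)(C)O1 | intermediate
11 | 5-hydroxy-7-(methoxymethoxy)-6-[(1E)-7-methyl-3-methylideneocta-1,6-dien-1-yl]-4H-chromen-4-one | CC(C)=CCCC(=C)/C=C/c1c(OCOC)cc2occc(=O)c2c1O | intermediate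
12 | 1-(4-hydroxyphenyl)ethanone | CC(=O)c1ccc(O)cc1 | starting material
13 | 1-bromo-3-methylbut-2-ene | CC(C)=CCBr | starting material
14 | sodium 4-acetylphenolate | CC(=O)c1ccc([O-])cc1.[Na+] | intermediate
15 | 1-[4-hydroxy-3-(3-methylbut-2-en-1-yl)phenyl]ethanone | CC(=O)c1ccc(O)c(CC=C(C)C)c1 | intermediate
16 | ethyl 3-[4-hydroxy-3-(3-methylbut-2-en-1-yl)phenyl]-3-oxopropanoate | CCOC(=O)CC(=O)c1ccc(O)c(CC=C(C)C)c1 | intermediate
17 | 2,4-dihydroxybenzaldehyde | O=Cc1ccc(O)cc1O | starting material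
18 | 7-hydroxy-3-[4-hydroxy-3-(3-methylbut-2-en-1-yl)benzoyl]-2H-chromen-2-one | O=C(c1ccc(O)c(CC=C(C)C)c1)c1cc2ccc(O)cc2oc1=O | intermediate
19 | rac-(6aS,7S,10aR)-3-hydroxy-6a-[4-hydroxy-3-(3-methylbut-2-en-1-yl)benzoyl]-7-[5-hydroxy-7-(methoxymethoxy)-4-oxo-4H-chromen-6-yl]-9-(4-methylpent-3-en-1-yl)-6a,7,10,10a-tetrahydro-6H-benzo[c]chromen-6-one (cis ring fusion; chromonyl cis to the lactone carbonyl) | CC(C)=CCCC1=C[C@@H](c2c(OCOC)cc3occc(=O)c3c2O)[C@@]2(C(=O)c3ccc(O)c(CC=C(C)C)c3)C(=O)Oc3cc(O)ccc3[C@H]2C1 | intermediate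
20 | rac-(1S,2S,6R)-6-(2,4-dihydroxyphenyl)-1-[4-hydroxy-3-(3-methylbut-2-en-1-yl)benzoyl]-2-[5-hydroxy-7-(methoxymethoxy)-4-oxo-4H-chromen-6-yl]-4-(4-methylpent-3-en-1-yl)cyclohex-3-ene-1-carboxylic acid | CC(C)=CCCC1=C[C@@H](c2c(OCOC)cc3occc(=O)c3c2O)[C@@](C(=O)c2ccc(O)c(CC=C(C)C)c2)(C(=O)O)[C@@H](c2ccc(O)cc2O)C1 | intermediate
21 | rac-6-[(1R,5S,6R)-5-(2,4-dihydroxyphenyl)-6-[4-hydroxy-3-(3-methylbut-2-en-1-yl)benzoyl]-3-(4-methylpent-3-en-1-yl)cyclohex-2-en-1-yl]-5-hydroxy-7-(methoxymethoxy)-4H-chromen-4-one | CC(C)=CCCC1=C[C@@H](c2c(OCOC)cc3occc(=O)c3c2O)[C@H](C(=O)c2ccc(O)c(CC=C(C)C)c2)[C@@H](c2ccc(O)cc2O)C1 | intermediate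
22 | 4-bromobenzene-1,3-diol | Oc1ccc(Br)c(O)c1 | starting material
23 | 1-bromo-2,4-bis(methoxymethoxy)benzene | COCOc1ccc(Br)c(OCOC)c1 | intermediate
24 | [2,4-bis(methoxymethoxy)phenyl]lithium | [Li]c1ccc(OCOC)cc1OCOC | intermediate
25 | lithium [2,4-bis(methoxymethoxy)phenyl]tri(propan-2-yloxy)borate | COCOc1ccc([B-](OC(C)C)(OC(C)C)OC(C)C)c(OCOC)c1.[Li+] | intermediate
26 | [2,4-bis(methoxymethoxy)phenyl]boronic acid | COCOc1ccc(B(O)O)c(OCOC)c1 | intermediate
27 | (2S)-2-[2,4-bis(methoxymethoxy)phenyl]-6-[(1R,5S,6R)-5-(2,4-dihydroxyphenyl)-6-[4-hydroxy-3-(3-methylbut-2-en-1-yl)benzoyl]-3-(4-methylpent-3-en-1-yl)cyclohex-2-en-1-yl]-5-hydroxy-7-(methoxymethoxy)-2,3-dihydro-4H-chromen-4-one | CC(C)=CCCC1=C[C@@H](c2c(OCOC)cc3c(c2O)C(=O)C[C@@H](c2ccc(OCOC)cc2OCOC)O3)[C@H](C(=O)c2ccc(O)c(CC=C(C)C)c2)[C@@H](c2ccc(O)cc2O)C1 | intermediate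
28 | (2S)-2-(2,4-dihydroxyphenyl)-6-[(1R,5S,6R)-5-(2,4-dihydroxyphenyl)-6-[4-hydroxy-3-(3-methylbut-2-en-1-yl)benzoyl]-3-(4-methylpent-3-en-1-yl)cyclohex-2-en-1-yl]-5,7-dihydroxy-2,3-dihydro-4H-chromen-4-one | CC(C)=CCCC1=C[C@@H](c2c(O)cc3c(c2O)C(=O)C[C@@H](c2ccc(O)cc2O)O3)[C@H](C(=O)c2ccc(O)c(CC=C(C)C)c2)[C@@H](c2ccc(O)cc2O)C1 | target

**Step count and risks**

Total step count: 13. Longest linear sequence: 8 steps (steps 1, 2, 3, 5, 8, 9, 12 and 13, from 1 to 28).

Steps most likely to fail: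

Step 8. The cycloaddition creates a quaternary carbon next to the carbon that carries a 2,6-dioxygenated aryl group, so it may be slow. The coumarin can also react as a 1-oxadiene (hetero-Diels–Alder), and the all-trans outcome depends on the benzopyranone, not the aroyl group, taking the endo position. The fallback gives up the coumarin, sets out from 11, 15 and 17 and comes back to the route at 28. Ketone 15 is protected (MOMCl, iPr2NEt) to 1-[4-(methoxymethoxy)-3-(3-methylbut-2-en-1-yl)phenyl]ethanone F1, and aldehyde 17 (MOMCl, 2.5 equiv) to 2,4-bis(methoxymethoxy)benzaldehyde F2. Claisen–Schmidt condensation (KOH, EtOH) joins them to (2E)-3-[2,4-bis(methoxymethoxy)phenyl]-1-[4-(methoxymethoxy)-3-(3-methylbut-2-en-1-yl)phenyl]prop-2-en-1-one F3. F3 is heated with 11 (toluene, 150 °C, sealed tube, or 10 kbar in CH2Cl2) in a direct intermolecular Diels–Alder reaction, and the all-trans adduct rac-6-[(1R,5S,6R)-5-[2,4-bis(methoxymethoxy)phenyl]-6-[4-(methoxymethoxy)-3-(3-methylbut-2-en-1-yl)benzoyl]-3-(4-methylpent-3-en-1-yl)cyclohex-2-en-1-yl]-5-hydroxy-7-(methoxymethoxy)-4H-chromen-4-one F4 is separated from its cis,trans isomer. F4 is arylated with 26 under the conditions of step 12 to (2S)-2-[2,4-bis(methoxymethoxy)phenyl]-6-[(1R,5S,6R)-5-[2,4-bis(methoxymethoxy)phenyl]-6-[4-(methoxymethoxy)-3-(3-methylbut-2-en-1-yl)benzoyl]-3-(4-methylpent-3-en-1-yl)cyclohex-2-en-1-yl]-5-hydroxy-7-(methoxymethoxy)-2,3-dihydro-4H-chromen-4-one F5 (diastereomers separated), and F5 is deprotected as in step 13 to give 28.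

Step 12. The arylation is run late, on a polyphenolic racemate, and needs a large excess of boronic acid. The fallback moves the arylation forward, sets out from 11 and comes back at 27. Compound 11 is arylated first (26, same rhodium catalyst) to (2S)-2-[2,4-bis(methoxymethoxy)phenyl]-5-hydroxy-7-(methoxymethoxy)-6-[(1E)-7-methyl-3-methylideneocta-1,6-dien-1-yl]-2,3-dihydro-4H-chromen-4-one F6. Coumarin 18 is made from 16 and 17 as in step 8 but filtered off, then heated with F6 (1,2-dichlorobenzene, 135 °C, no amine present). After separation of the two diastereomers this gives (6aS,7S,10aR)-7-[(2S)-2-[2,4-bis(methoxymethoxy)phenyl]-5-hydroxy-7-(methoxymethoxy)-4-oxo-3,4-dihydro-2H-chromen-6-yl]-3-hydroxy-6a-[4-hydroxy-3-(3-methylbut-2-en-1-yl)benzoyl]-9-(4-methylpent-3-en-1-yl)-6a,7,10,10a-tetrahydro-6H-benzo[c]chromen-6-one F7. Neutral ester cleavage with Me3SnOH (1,2-dichloroethane, 70 °C), decarboxylation on mild acidification and equilibration of C6' with Et3N in MeOH give 27 without exposing the flavanone to hydroxide.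

Step 5. At the Heck stage the triflate and the vinylboronate can cross-couple directly (giving myrcene), or the dienylboronate can be lost before the hindered iodide reacts. The fallback builds the two bonds in the opposite order, sets out from 5 and 8 and comes back at 11. Iodide 5 is vinylated with CH2=CHBF3K (PdCl2(dppf), Cs2CO3, THF/H2O, 60 °C) to 6-ethenyl-5-hydroxy-7-(methoxymethoxy)-4H-chromen-4-one F8, and a Heck–Mizoroki coupling of F8 with triflate 8 (Pd(OAc)2, PPh3, Et3N, DMF, 80 °C) gives 11.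

**Further compounds**

F1 | step 8 | 1-[4-(methoxymethoxy)-3-(3-methylbut-2-en-1-yl)phenyl]ethanone | CC(=O)c1ccc(OCOC)c(CC=C(C)C)c1
F2 | step 8 | 2,4-bis(methoxymethoxy)benzaldehyde | COCOc1ccc(C=O)c(OCOC)c1
F3 | step 8 | (2E)-3-[2,4-bis(methoxymethoxy)phenyl]-1-[4-(methoxymethoxy)-3-(3-methylbut-2-en-1-yl)phenyl]prop-2-en-1-one | COCOc1ccc(/C=C/C(=O)c2ccc(OCOC)c(CC=C(C)C)c2)c(OCOC)c1
F4 | step 8 | rac-6-[(1R,5S,6R)-5-[2,4-bis(methoxymethoxy)phenyl]-6-[4-(methoxymethoxy)-3-(3-methylbut-2-en-1-yl)benzoyl]-3-(4-methylpent-3-en-1-yl)cyclohex-2-en-1-yl]-5-hydroxy-7-(methoxymethoxy)-4H-chromen-4-one | CC(C)=CCCC1=C[C@@H](c2c(OCOC)cc3occc(=O)c3c2O)[C@H](C(=O)c2ccc(OCOC)c(CC=C(C)C)c2)[C@@H](c2ccc(OCOC)cc2OCOC)C1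
F5 | step 8 | (2S)-2-[2,4-bis(methoxymethoxy)phenyl]-6-[(1R,5S,6R)-5-[2,4-bis(methoxymethoxy)phenyl]-6-[4-(methoxymethoxy)-3-(3-methylbut-2-en-1-yl)benzoyl]-3-(4-methylpent-3-en-1-yl)cyclohex-2-en-1-yl]-5-hydroxy-7-(methoxymethoxy)-2,3-dihydro-4H-chromen-4-one | CC(C)=CCCC1=C[C@@H](c2c(OCOC)cc3c(c2O)C(=O)C[C@@H](c2ccc(OCOC)cc2OCOC)O3)[C@H](C(=O)c2ccc(OCOC)c(CC=C(C)C)c2)[C@@H](c2ccc(OCOC)cc2OCOC)C1
F6 | step 12 | (2S)-2-[2,4-bis(methoxymethoxy)phenyl]-5-hydroxy-7-(methoxymethoxy)-6-[(1E)-7-methyl-3-methylideneocta-1,6-dien-1-yl]-2,3-dihydro-4H-chromen-4-one | CC(C)=CCCC(=C)/C=C/c1c(OCOC)cc2c(c1O)C(=O)C[C@@H](c1ccc(OCOC)cc1OCOC)O2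
F7 | step 12 | (6aS,7S,10aR)-7-[(2S)-2-[2,4-bis(methoxymethoxy)phenyl]-5-hydroxy-7-(methoxymethoxy)-4-oxo-3,4-dihydro-2H-chromen-6-yl]-3-hydroxy-6a-[4-hydroxy-3-(3-methylbut-2-en-1-yl)benzoyl]-9-(4-methylpent-3-en-1-yl)-6a,7,10,10a-tetrahydro-6H-benzo[c]chromen-6-one | CC(C)=CCCC1=C[C@@H](c2c(OCOC)cc3c(c2O)C(=O)C[C@@H](c2ccc(OCOC)cc2OCOC)O3)[C@@]2(C(=O)c3ccc(O)c(CC=C(C)C)c3)C(=O)Oc3cc(O)ccc3[C@H]2C1
F8 | step 5 | 6-ethenyl-5-hydroxy-7-(methoxymethoxy)-4H-chromen-4-one | C=Cc1c(OCOC)cc2occc(=O)c2c1O
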